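Early on, the second substrate works against you: at 20.0 h alpha, charged with half as much of it, shows 6.4% of target, more than the 4.0% of beta at 19.99 h. Beta is the flask you are asked about.

the same everywhere: starting material 0.045 M; reagent 0.0675 M; free catalyst 3.1 mM
- beta: second substrate 0.045 M; capture agent 4.5 mM; the very flask that is asked about, followed so far
- alpha: second substrate 0.022 M; capture agent 4.5 mM; run made earlier
- flask: second substrate 0.0450 M; capture agent 4.50 mM; time 8.0 d

- beta (time / d: target / %): 0.833: 4.0; 1.67: 7.3; 3.00: 8.3; 4.00: 10.2; 5.00: 11.1; 6.00: 11.1
- alpha (time / h: target / %): 5.00: 1.8; 10.0: 4.4; 15.0: 4.6; 20.0: 6.4; 25.0: 6.6; 30.0: 7.4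

(standard deviation of a reading: 0.5 percentage points)

- what is taken out of target is counted as made
- additions bring no volume worth counting

- oak: change nothing and wait 4.0 d more
- cedar: at 8.0 d add free catalyst, 100% of the amount charged, then wait 4.0 d
- alder: at 8.0 d take out 90% of the target then present, then wait 4.0 d
- birch: at 8.0 d add reagent, 50.0% of the amount charged, then wait 4.0 d

* target, in percent of the starting material first charged, at 8.0 d
* what to do for the largest gain in target; "none" if nothing gains more than 2 percentage points (oak / cedar / alder / birch / none)
* target present, with what was taken out counted in, in percent of the starting material first charged, after cedar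
* target present, with what was taken out counted in, in percent of the starting material first charged, after birch

Then beta flattens: 11.1% at 5.00 d, 11.1% at 6.00 d, with a scatter of 0.5 percentage points. Target there accounts for 11.1% of the starting material, so read the plateau against the catalyst instead. One turn of the whole catalyst charge makes 6.89% of the starting material into target, so beta's plateau reads as 1.61 turns. That target per catalyst charged at the stall, the turnover number, is the number to carry.

Now turn each setting by hand. Oak: beta's last two readings are flat, so you reckon 11.1% at 8.0 d and no gain from waiting. Alder: taking target out pays if target itself stalls the catalyst, and you assume it doesn't. Birch: you read the flat stretch as a stopped catalyst, which more reagent doesn't restart, so you reckon 11.1% again. Cedar: you let a fresh charge of 100% make another 1.61 turns, so you reckon 22.2%.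

The forecast gives 11.8% (10.8% to 13%) at 8.0 d and 12.3% (11.2% to 14.5%) after birch. It picks cedar, with 18% (13.5% to 23%): “Fresh catalyst should restart the reaction”. Your cedar figure stands higher than its figure.

The flask gives 11.2% at 8.0 d. Cedar adds 10 points and ends at 21.5%, well ahead of oak with 0.24 points, alder with 0.28 points and birch with 0.53 points, which ends at 11.8%. The choice is cedar.

    starting material + free catalyst ⇌ catalyst intermediate A (K = 23.0 M⁻¹, k = 0.210 M⁻¹ min⁻¹)
    reagent + catalyst intermediate A → free catalyst + target (k = 0.0770 M⁻¹ min⁻¹)
    second substrate + free catalyst ⇌ catalyst intermediate B (K = 64.0 M⁻¹, k = 4.00 M⁻¹ min⁻¹)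
    reagent + catalyst intermediate B → free catalyst + second product (k = 0.210 M⁻¹ min⁻¹)
    catalyst intermediate A + capture agent → trapped intermediate (k = 0.670 M⁻¹ min⁻¹)
    target + free catalyst ⇌ isomer of the product + free catalyst, rate k6*[free catalyst]*[target] forward; the back reaction follows from the equilibrium constant (K = 0.280, k = 0.0430 M⁻¹ min⁻¹)

Cedar's rise from 11.2% to 21.5% counts 1.49 turns of the fresh charge, against the 1.61 read off beta's plateau. In the scheme, catalyst intermediate A goes on to target at its rate constant times [reagent] and is trapped at its rate constant times [capture agent], a ratio of 1.72 at the charges. The forecast's 11.8% would be wrong for a charge of reagent of 0.0929 M, where the answer at 8.0 d has moved by 5 points. For a neighbour flask charged with 0.27 M of reagent, you scale beta's turnover number with [reagent] and reckon 6.45 turns, or 44.4% of target, and that flask holds 50.0% at 8.0 d, with 92.9% of its catalyst as trapped intermediate.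

The earlier runs and the new flask are simulated with constants of no real substance, and the scatter is random.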